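**Retrosynthetic overview**
1. Last bond: the ester between the primary alcohol of the lactone half and the acrylic acid of the cyclohexene half, followed by two deprotections.
2. Both halves come from one bicyclic β-lactone: loss of CO2 gives the cyclohexene half; inversion at the side-chain carbon, re-olefination and β-lactone to seven-membered-lactone ring expansion give the lactone half.
3. The β-lactone comes from an acyclic keto acid by an aldol-lactonisation that closes the cyclohexane and the four-membered lactone together.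
4. The keto acid comes from ozonolysis and olefination of a trans-3,4-disubstituted cyclohexene made from (S)-cryptone (isovaleraldehyde + methyl vinyl ketone).
5. Ring order: cryptone ring (step 2, cut open in step 8); cyclohexane + β-lactone (step 10); cyclohexene by CO2 loss (step 11); seven-membered lactone (step 14).

Assumption: the SMILES is taken literally, so the acrylate-bearing ring carbon is trans to isopropyl in the lactone half but cis to isopropyl in the cyclohexene half.

Step 1
Reactants: 1 3-methylbutanal (isovaleraldehyde); 2 but-3-en-2-one (methyl vinyl ketone)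
Product: 3 (2S)-5-oxo-2-(propan-2-yl)hexanal
Conditions: (S)-2-[methoxy(diphenyl)methyl]pyrrolidine (5 mol%), ethyl 3,4-dihydroxybenzoate (20 mol%), neat, 4 °C
Reagents that add atoms: none
Why: Enamine-catalysed Michael addition (Gellman/Hayashi type) in which the diphenylmethyl group shields one face of the E-enamine, so the enone adds to the Si face of the α-carbon and sets the S centre that becomes the isopropyl-bearing carbon of both halves.

Step 2
Reactants: 3 (2S)-5-oxo-2-(propan-2-yl)hexanal
Product: 4 (4S)-4-(propan-2-yl)cyclohex-2-en-1-one ((S)-cryptone)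
Conditions: LiOH (10 mol%), iPrOH, 23 °C
Reagents that add atoms: none
Why: Intramolecular aldol condensation (Robinson-type closure) of the 1,5-keto aldehyde, which is known to proceed without erosion of the γ-stereocentre.

Step 3
Reactants: 4 (S)-cryptone; 5 tert-butyl[(1-methoxyethenyl)oxy]dimethylsilane
Product: 7 methyl 2-[(1S,6S)-6-(propan-2-yl)-3-(trifluoromethanesulfonyloxy)cyclohex-2-en-1-yl]acetate, via silyl enol ether 6 (not isolated)
Conditions: TBSOTf (5 mol%), CH2Cl2, −78 °C; concentrate; then CsF, PhNTf2, DME, 23 °C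
Reagents that add atoms: N-phenylbis(trifluoromethanesulfonimide), O=S(=O)(N(c1ccccc1)S(=O)(=O)C(F)(F)F)C(F)(F)F
Why: Mukaiyama–Michael addition occurs axially on the face anti to the C4 isopropyl group (trans 3,4 relationship), and the regiodefined enol silane is converted by fluoride into the enol triflate without moving the double bond.

Step 4
Reactants: 7 enol triflate; 8 (tributylstannyl)methanol
Product: 9 methyl 2-[(1S,6S)-3-(hydroxymethyl)-6-(propan-2-yl)cyclohex-2-en-1-yl]acetate
Conditions: Pd(PPh3)4 (5 mol%), LiCl, 1,4-dioxane, 100 °C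
Reagents that add atoms: none
Why: Stille (Migita–Kosugi) hydroxymethylation of the enol triflate, which installs the CH2OH carbon of both halves with no effect on the stereocentres.

Step 5
Reactants: 9 allylic alcohol
Product: 10 methyl 2-[(1S,6S)-3-{[(tert-butyldimethylsilyl)oxy]methyl}-6-(propan-2-yl)cyclohex-2-en-1-yl]acetate
Conditions: TBSCl, imidazole, DMF, 23 °C
Reagents that add atoms: tert-butyl(chloro)dimethylsilane, C[Si](C)(Cl)C(C)(C)C
Why: Standard silylation of the primary alcohol, needed because a free hydroxyl would be acylated in step 10.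

Step 6
Reactants: 11 prop-2-en-1-yl (diethoxyphosphoryl)acetate (allyl diethylphosphonoacetate); 12 paraformaldehyde
Product: 13 prop-2-en-1-yl 2-(diethoxyphosphoryl)-3-hydroxypropanoate (racemic)
Conditions: piperidine (5 mol%), THF, 60 °C
Reagents that add atoms: none
Why: Amine-catalysed aldol-type hydroxymethylation of the phosphonoacetate, stopped at the adduct by using one equivalent of formaldehyde and only catalytic base.

Step 7
Reactants: 13 hydroxymethyl phosphonate
Product: 14 prop-2-en-1-yl 3-[(tert-butyldimethylsilyl)oxy]-2-(diethoxyphosphoryl)propanoate (racemic)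
Conditions: TBSCl, imidazole, CH2Cl2, 0 °C
Reagents that add atoms: tert-butyl(chloro)dimethylsilane, C[Si](C)(Cl)C(C)(C)C
Why: Silylation gives a Horner–Wadsworth–Emmons reagent that carries the protected hydroxymethyl group; its stereocentre is lost on deprotonation.

Step 8
Reactants: 10 silyl-protected cyclohexene ester; 14 silyloxy phosphonate
Product: 16 6-methyl 1-prop-2-en-1-yl (2E,4S)-2-{[(tert-butyldimethylsilyl)oxy]methyl}-4-[(3S)-7-[(tert-butyldimethylsilyl)oxy]-2-methyl-6-oxoheptan-3-yl]hex-2-enedioate, via keto aldehyde 15 (not isolated)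
Conditions: O3, CH2Cl2, −78 °C; PPh3; then 14, NaH, THF, −78 to 0 °C
Reagents that add atoms: ozone, [O-][O+]=O
Why: Ozonolysis of the only C=C opens the ring to a ketone and an α-branched aldehyde, and an immediate Horner–Wadsworth–Emmons reaction on the aldehyde (faster than epimerisation or attack on the ketone) gives the E enoate with the ester trans to the branched carbon, so both stereocentres are carried over unchanged.

Step 9
Reactants: 16 keto diester
Product: 17 (3S,4E)-6-[(tert-butyldimethylsilyl)oxy]-3-[(3S)-7-[(tert-butyldimethylsilyl)oxy]-2-methyl-6-oxoheptan-3-yl]-5-[(prop-2-en-1-yloxy)carbonyl]hex-4-enoic acid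
Conditions: LiOH (1.2 equiv), THF/H2O, 0 °C; then aq. HCl to pH 4
Reagents that add atoms: lithium hydroxide, [Li+].[OH-]
Why: Chemoselective saponification, since the unhindered aliphatic methyl ester hydrolyses far faster than the trisubstituted conjugated allyl ester.

Step 10
Reactants: 17 keto acid
Product: 18 prop-2-en-1-yl (2E)-2-{[(tert-butyldimethylsilyl)oxy]methyl}-3-[(1S,2S,3S,6R)-6-{[(tert-butyldimethylsilyl)oxy]methyl}-8-oxo-3-(propan-2-yl)-7-oxabicyclo[4.2.0]octan-2-yl]prop-2-enoate
Conditions: 2-bromo-1-propylpyridinium triflate, 4-pyrrolidinopyridine, iPr2NEt, CH2Cl2, 23 °C, 48 h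
Reagents that add atoms: none
Why: Romo nucleophile-catalysed aldol-lactonisation closes the cyclohexane and the β-lactone in one operation; allylic 1,3-strain keeps the C–H of the alkenyl-bearing carbon in the ammonium-enolate plane so the alkenyl arm is anti to the forming bond, the isopropyl group is cis to that arm, and the ketone oxygen must face the acyl carbon to lactonise, which puts the acyl carbon trans to isopropyl and the silyloxymethyl group on the isopropyl face.

Step 11
Reactants: 18 bicyclic β-lactone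
Product: 19 prop-2-en-1-yl (2E)-2-{[(tert-butyldimethylsilyl)oxy]methyl}-3-[(1R,6S)-3-{[(tert-butyldimethylsilyl)oxy]methyl}-6-(propan-2-yl)cyclohex-2-en-1-yl]prop-2-enoate
Conditions: DMF, 130 °C
Reagents that add atoms: none
Why: Thermal [2+2] cycloreversion of the β-lactone (stereospecific decarboxylation) places the trisubstituted alkene between the two former aldol carbons and leaves the cis relationship of isopropyl and side chain, set in step 3, untouched.

Step 12
Reactants: 19 allyl ester
Product: 20 (2E)-2-{[(tert-butyldimethylsilyl)oxy]methyl}-3-[(1R,6S)-3-{[(tert-butyldimethylsilyl)oxy]methyl}-6-(propan-2-yl)cyclohex-2-en-1-yl]prop-2-enoic acid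
Conditions: Pd(PPh3)4 (5 mol%), morpholine, THF, 23 °C
Reagents that add atoms: none
Why: Tsuji–Trost deallylation via a π-allylpalladium complex trapped by morpholine, neutral enough to leave silyl ethers and the skipped diene alone.

Step 13
Reactants: 18 bicyclic β-lactone; 14 silyloxy phosphonate
Product: 23 prop-2-en-1-yl (2E)-2-{[(tert-butyldimethylsilyl)oxy]methyl}-3-[(1S,2R,3S,6R)-6-{[(tert-butyldimethylsilyl)oxy]methyl}-8-oxo-3-(propan-2-yl)-7-oxabicyclo[4.2.0]octan-2-yl]prop-2-enoate, via cis-formyl β-lactone 21 (not isolated), via trans-formyl β-lactone 22 (not isolated)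
Conditions: O3 (excess), CH2Cl2, −78 °C; PPh3; then 14 (3 equiv), LiCl, DBU, MeCN, 0 to 23 °C
Reagents that add atoms: ozone, [O-][O+]=O
Why: Ozonolysis unmasks the formyl group from the enoate (which served as a masked aldehyde through step 10), DBU equilibrates the axial aldehyde, which is cis to isopropyl and 1,3-syn to the silyloxymethyl group, to the equatorial epimer, and a Masamune–Roush Horner–Wadsworth–Emmons reaction gives the E enoate, so the side-chain carbon ends trans to isopropyl and cis to the lactone carbonyl.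

Step 14
Reactants: 23 epimerised β-lactone
Product: 25 prop-2-en-1-yl (5aR,6S,9R,9aS)-9-hydroxy-9-(hydroxymethyl)-1-oxo-6-(propan-2-yl)-1,3,5a,6,7,8,9,9a-octahydro-2-benzoxepine-4-carboxylate, via diol β-lactone 24 (not isolated)
Conditions: HF·pyridine, pyridine, THF, 0 to 23 °C; then Et3N (cat.), CH2Cl2, 23 °C
Reagents that add atoms: none
Why: Desilylation frees the allylic primary alcohol, which sits gauche to the axial β-lactone carbonyl and opens the strained ring by intramolecular transesterification (ring expansion) to the cis-fused seven-membered lactone while releasing the tertiary alcohol; the neopentyl alcohol is anti to that carbonyl in the chair and cannot reach it.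

Step 15
Reactants: 25 lactone diol; 20 cyclohexene acid
Product: 26 prop-2-en-1-yl (5aR,6S,9R,9aS)-9-({[(2E)-2-{[(tert-butyldimethylsilyl)oxy]methyl}-3-[(1R,6S)-3-{[(tert-butyldimethylsilyl)oxy]methyl}-6-(propan-2-yl)cyclohex-2-en-1-yl]prop-2-enoyl]oxy}methyl)-9-hydroxy-1-oxo-6-(propan-2-yl)-1,3,5a,6,7,8,9,9a-octahydro-2-benzoxepine-4-carboxylate
Conditions: 20, 2,4,6-trichlorobenzoyl chloride, Et3N, THF; then 25, DMAP, toluene, 40 °C
Reagents that add atoms: none
Why: Yamaguchi esterification acylates the primary alcohol only, because the tertiary alcohol is far too hindered; the thermodynamically preferred E enoate geometry is not at risk.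

Step 16
Reactants: 26 coupled allyl ester
Product: 27 (5aR,6S,9R,9aS)-9-({[(2E)-2-{[(tert-butyldimethylsilyl)oxy]methyl}-3-[(1R,6S)-3-{[(tert-butyldimethylsilyl)oxy]methyl}-6-(propan-2-yl)cyclohex-2-en-1-yl]prop-2-enoyl]oxy}methyl)-9-hydroxy-1-oxo-6-(propan-2-yl)-1,3,5a,6,7,8,9,9a-octahydro-2-benzoxepine-4-carboxylic acid
Conditions: Pd(PPh3)4 (5 mol%), morpholine, THF, 23 °C
Reagents that add atoms: none
Why: Tsuji–Trost deallylation frees the ring carboxylic acid without touching the lactone, the inter-half ester or the silyl ethers.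

Step 17
Reactants: 27 bis-silyl acid
Product: 28 CNP0361406.6
Conditions: HF·pyridine, pyridine, THF, 0 to 23 °C
Reagents that add atoms: none
Why: Mildly acidic fluoride desilylation of the two primary silyl ethers, which avoids the acyl migration and lactone opening that basic fluoride could cause.

**Compound list**
1 | 3-methylbutanal (isovaleraldehyde) | CC(C)CC=O | starting material
2 | but-3-en-2-one (methyl vinyl ketone) | CC(=O)C=C | starting material
3 | (2S)-5-oxo-2-(propan-2-yl)hexanal | CC(C)[C@H](CCC(C)=O)C=O | intermediate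
4 | (4S)-4-(propan-2-yl)cyclohex-2-en-1-one, (S)-cryptone | CC(C)[C@@H]1CCC(=O)C=C1 | intermediate
5 | tert-butyl[(1-methoxyethenyl)oxy]dimethylsilane | C=C(OC)O[Si](C)(C)C(C)(C)C | starting material
6 | methyl 2-[(1S,6S)-3-[(tert-butyldimethylsilyl)oxy]-6-(propan-2-yl)cyclohex-2-en-1-yl]acetate (silyl enol ether; acetate arm trans to isopropyl) | CC(C)[C@@H]1CCC(O[Si](C)(C)C(C)(C)C)=C[C@H]1CC(=O)OC | intermediate
7 | methyl 2-[(1S,6S)-6-(propan-2-yl)-3-(trifluoromethanesulfonyloxy)cyclohex-2-en-1-yl]acetate | CC(C)[C@@H]1CCC(OS(=O)(=O)C(F)(F)F)=C[C@H]1CC(=O)OC | intermediate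
8 | (tributylstannyl)methanol | CCCC[Sn](CCCC)(CCCC)CO | starting material
9 | methyl 2-[(1S,6S)-3-(hydroxymethyl)-6-(propan-2-yl)cyclohex-2-en-1-yl]acetate | CC(C)[C@@H]1CCC(CO)=C[C@H]1CC(=O)OC | intermediate
10 | methyl 2-[(1S,6S)-3-{[(tert-butyldimethylsilyl)oxy]methyl}-6-(propan-2-yl)cyclohex-2-en-1-yl]acetate | CC(C)[C@@H]1CCC(CO[Si](C)(C)C(C)(C)C)=C[C@H]1CC(=O)OC | intermediate
11 | prop-2-en-1-yl (diethoxyphosphoryl)acetate | C=CCOC(=O)CP(=O)(OCC)OCC | starting material
12 | paraformaldehyde (formaldehyde unit shown) | C=O | starting material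
13 | prop-2-en-1-yl 2-(diethoxyphosphoryl)-3-hydroxypropanoate (racemic) | C=CCOC(=O)C(CO)P(=O)(OCC)OCC | intermediate
14 | prop-2-en-1-yl 3-[(tert-butyldimethylsilyl)oxy]-2-(diethoxyphosphoryl)propanoate (racemic) | C=CCOC(=O)C(CO[Si](C)(C)C(C)(C)C)P(=O)(OCC)OCC | intermediate
15 | methyl (3S,4S)-8-[(tert-butyldimethylsilyl)oxy]-3-formyl-7-oxo-4-(propan-2-yl)octanoate | CC(C)[C@H](CCC(=O)CO[Si](C)(C)C(C)(C)C)[C@@H](C=O)CC(=O)OC | intermediate
16 | 6-methyl 1-prop-2-en-1-yl (2E,4S)-2-{[(tert-butyldimethylsilyl)oxy]methyl}-4-[(3S)-7-[(tert-butyldimethylsilyl)oxy]-2-methyl-6-oxoheptan-3-yl]hex-2-enedioate | CC(C)[C@H](CCC(=O)CO[Si](C)(C)C(C)(C)C)[C@@H](/C=C(\CO[Si](C)(C)C(C)(C)C)C(=O)OCC=C)CC(=O)OC | intermediate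
17 | (3S,4E)-6-[(tert-butyldimethylsilyl)oxy]-3-[(3S)-7-[(tert-butyldimethylsilyl)oxy]-2-methyl-6-oxoheptan-3-yl]-5-[(prop-2-en-1-yloxy)carbonyl]hex-4-enoic acid | CC(C)[C@H](CCC(=O)CO[Si](C)(C)C(C)(C)C)[C@@H](/C=C(\CO[Si](C)(C)C(C)(C)C)C(=O)OCC=C)CC(=O)O | intermediate
18 | prop-2-en-1-yl (2E)-2-{[(tert-butyldimethylsilyl)oxy]methyl}-3-[(1S,2S,3S,6R)-6-{[(tert-butyldimethylsilyl)oxy]methyl}-8-oxo-3-(propan-2-yl)-7-oxabicyclo[4.2.0]octan-2-yl]prop-2-enoate (alkenyl arm cis to isopropyl, trans to lactone carbonyl) | CC(C)[C@@H]1CC[C@@]2(CO[Si](C)(C)C(C)(C)C)OC(=O)[C@H]2[C@@H]1/C=C(\CO[Si](C)(C)C(C)(C)C)C(=O)OCC=C | intermediate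
19 | prop-2-en-1-yl (2E)-2-{[(tert-butyldimethylsilyl)oxy]methyl}-3-[(1R,6S)-3-{[(tert-butyldimethylsilyl)oxy]methyl}-6-(propan-2-yl)cyclohex-2-en-1-yl]prop-2-enoate | C=CCOC(=O)/C(=C/[C@H]1C=C(CO[Si](C)(C)C(C)(C)C)CC[C@H]1C(C)C)CO[Si](C)(C)C(C)(C)C | intermediate
20 | (2E)-2-{[(tert-butyldimethylsilyl)oxy]methyl}-3-[(1R,6S)-3-{[(tert-butyldimethylsilyl)oxy]methyl}-6-(propan-2-yl)cyclohex-2-en-1-yl]prop-2-enoic acid | OC(=O)/C(=C/[C@H]1C=C(CO[Si](C)(C)C(C)(C)C)CC[C@H]1C(C)C)CO[Si](C)(C)C(C)(C)C | intermediate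
21 | (1S,2R,3S,6R)-6-{[(tert-butyldimethylsilyl)oxy]methyl}-8-oxo-3-(propan-2-yl)-7-oxabicyclo[4.2.0]octane-2-carbaldehyde (formyl cis to isopropyl) | CC(C)[C@@H]1CC[C@@]2(CO[Si](C)(C)C(C)(C)C)OC(=O)[C@H]2[C@@H]1C=O | intermediate
22 | (1S,2S,3S,6R)-6-{[(tert-butyldimethylsilyl)oxy]methyl}-8-oxo-3-(propan-2-yl)-7-oxabicyclo[4.2.0]octane-2-carbaldehyde (formyl trans to isopropyl) | CC(C)[C@@H]1CC[C@@]2(CO[Si](C)(C)C(C)(C)C)OC(=O)[C@H]2[C@H]1C=O | intermediate
23 | prop-2-en-1-yl (2E)-2-{[(tert-butyldimethylsilyl)oxy]methyl}-3-[(1S,2R,3S,6R)-6-{[(tert-butyldimethylsilyl)oxy]methyl}-8-oxo-3-(propan-2-yl)-7-oxabicyclo[4.2.0]octan-2-yl]prop-2-enoate (alkenyl arm trans to isopropyl, cis to lactone carbonyl) | CC(C)[C@@H]1CC[C@@]2(CO[Si](C)(C)C(C)(C)C)OC(=O)[C@H]2[C@H]1/C=C(\CO[Si](C)(C)C(C)(C)C)C(=O)OCC=C | intermediate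
24 | prop-2-en-1-yl (2E)-2-(hydroxymethyl)-3-[(1S,2R,3S,6R)-6-(hydroxymethyl)-8-oxo-3-(propan-2-yl)-7-oxabicyclo[4.2.0]octan-2-yl]prop-2-enoate | CC(C)[C@@H]1CC[C@@]2(CO)OC(=O)[C@H]2[C@H]1/C=C(\CO)C(=O)OCC=C | intermediate
25 | prop-2-en-1-yl (5aR,6S,9R,9aS)-9-hydroxy-9-(hydroxymethyl)-1-oxo-6-(propan-2-yl)-1,3,5a,6,7,8,9,9a-octahydro-2-benzoxepine-4-carboxylate | CC(C)[C@@H]1CC[C@](O)(CO)[C@H]2C(=O)OCC(C(=O)OCC=C)=C[C@@H]12 | intermediate
26 | allyl ester of the coupled bis-silyl compound (name as in step 15) | CC(C)[C@@H]1CC[C@](O)(COC(=O)/C(=C/[C@H]2C=C(CO[Si](C)(C)C(C)(C)C)CC[C@H]2C(C)C)CO[Si](C)(C)C(C)(C)C)[C@H]2C(=O)OCC(C(=O)OCC=C)=C[C@@H]12 | intermediate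
27 | coupled bis-silyl carboxylic acid (name as in step 16) | CC(C)[C@@H]1CC[C@](O)(COC(=O)/C(=C/[C@H]2C=C(CO[Si](C)(C)C(C)(C)C)CC[C@H]2C(C)C)CO[Si](C)(C)C(C)(C)C)[C@H]2C(=O)OCC(C(=O)O)=C[C@@H]12 | intermediate
28 | CNP0361406.6, (5aR,6S,9R,9aS)-9-hydroxy-9-({[(2E)-2-(hydroxymethyl)-3-[(1R,6S)-3-(hydroxymethyl)-6-(propan-2-yl)cyclohex-2-en-1-yl]prop-2-enoyl]oxy}methyl)-1-oxo-6-(propan-2-yl)-1,3,5a,6,7,8,9,9a-octahydro-2-benzoxepine-4-carboxylic acid | CC(C)[C@@H]1CC[C@](O)(COC(=O)/C(=C/[C@H]2C=C(CO)CC[C@H]2C(C)C)CO)[C@H]2C(=O)OCC(C(=O)O)=C[C@@H]12 | target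

**Totals**
Total step count: 17.
Longest linear sequence: 13 steps (steps 1–5, 8–10, 13–17).

**Steps most likely to fail, with fallbacks**

Step 10. The bis-cyclisation of a ketone to a six-membered ring is the slowest case of this reaction, and its selectivity rests on substrate control alone. If it fails, leave the organocatalytic manifold and make the two rings one after the other. From 17, thiophenol with DCC and catalytic DMAP gives the S-phenyl thioester F1. Soft enolisation of the thioester with MgBr2·OEt2 and iPr2NEt in CH2Cl2 closes the cyclohexane by a chelated aldol to the β-hydroxy thioester F2, under the same allylic-strain control. Silver trifluoroacetate (AgOCOCF3) with iPr2NEt then closes the four-membered lactone and returns the route to 18.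

Step 13. Ozonolysis of an electron-poor enoate beside a β-lactone is slow and consumes the olefination partner twice. If it fails, carry the formyl group through the key step as a vinyl group instead, setting out from keto aldehyde 15. Aldehyde-selective Wittig methylenation (Ph3PCH3Br, KHMDS, THF, −78 °C) gives the vinyl keto ester F3. LiOH gives the vinyl keto acid F4, and the conditions of step 10 give the vinyl β-lactone F5. Ozonolysis of its terminal alkene is fast and delivers 21, which rejoins step 13 at the epimerisation and olefination.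

Step 14. After desilylation the neopentyl alcohol could compete for the β-lactone and give a five-membered lactone, or later isomerise the product to it. If so, change the order of events so that this alcohol is still protected when the ring expands. Treat 22 with the unprotected hydroxy phosphonate 13 (LiCl, DBU, MeCN). The allylic alkoxide formed in the olefination opens the β-lactone in the same flask to the silyl-protected seven-membered lactone F6, and HF·pyridine then gives 25.

Further compounds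
F1 | step 10 | S-phenyl thioester of 17 | CC(C)[C@H](CCC(=O)CO[Si](C)(C)C(C)(C)C)[C@@H](/C=C(\CO[Si](C)(C)C(C)(C)C)C(=O)OCC=C)CC(=O)Sc1ccccc1
F2 | step 10 | β-hydroxy S-phenyl thioester (cyclohexanol aldol with the ring configuration of 18) | CC(C)[C@@H]1CC[C@](O)(CO[Si](C)(C)C(C)(C)C)[C@@H](C(=O)Sc2ccccc2)[C@@H]1/C=C(\CO[Si](C)(C)C(C)(C)C)C(=O)OCC=C
F3 | step 13 | vinyl keto ester (15 with ethenyl in place of formyl, same configuration) | CC(C)[C@H](CCC(=O)CO[Si](C)(C)C(C)(C)C)[C@@H](C=C)CC(=O)OC
F4 | step 13 | vinyl keto acid | CC(C)[C@H](CCC(=O)CO[Si](C)(C)C(C)(C)C)[C@@H](C=C)CC(=O)O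
F5 | step 13 | vinyl β-lactone (21 with ethenyl in place of formyl, ethenyl cis to isopropyl) | CC(C)[C@@H]1CC[C@@]2(CO[Si](C)(C)C(C)(C)C)OC(=O)[C@H]2[C@@H]1C=C
F6 | step 14 | prop-2-en-1-yl (5aR,6S,9R,9aS)-9-{[(tert-butyldimethylsilyl)oxy]methyl}-9-hydroxy-1-oxo-6-(propan-2-yl)-1,3,5a,6,7,8,9,9a-octahydro-2-benzoxepine-4-carboxylate | CC(C)[C@@H]1CC[C@](O)(CO[Si](C)(C)C(C)(C)C)[C@H]2C(=O)OCC(C(=O)OCC=C)=C[C@@H]12
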